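**Minutes: order in free catalyst**

| flask | substrate | reagent | free catalyst | remark |
|---|---|---|---|---|
| winter | 0.75 M | 2 equiv | 2.5 mol% | run made earlier |
| summer | 1.1 M | 2 equiv | 2.5 mol% | run made earlier |
| flask | 1.5 M | 2.00 equiv | 2.5 mol% |  |

| run | time / h | target / % | substrate / % |
|---|---|---|---|
| winter | 0.667 | 0.5 | 34.4 |
| winter | 1.33 | 0.5 | 20.2 |
| winter | 3.00 | 2.5 | 9.5 |
| winter | 8.00 | 8.2 | 4.2 |
| summer | 0.667 | 0.7 | 26.4 |
| summer | 1.33 | 2.0 | 14.0 |
| summer | 3.00 | 5.3 | 5.8 |
| summer | 8.00 | 13.1 | 2.8 |

(scatter of a reading: 0.3 percentage points)

* apparent order in free catalyst when 5.0 % of the substrate are converted (percent change of the rate of making target for one percent more free catalyst charged)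

Between the first two readings the reciprocal of the substrate left climbed faster in the summer run than in the winter run, at 5.06 h⁻¹ against 3.08 h⁻¹. The process chemist opened by noting that this ratio of 1.64 lies nearer the ratio of charges, 1.47, than its square, 2.15, so she held that substrate leaves mainly by meeting substrate, with no catalyst in that step.

The kineticist scaled the winter slope to the flask's charge, which gave 0.512 min, and named this the pairing clock, the time in which substrate meeting substrate removes the asked conversion. He then followed one molecule to the fork: that clock holds no catalyst, so if catalyst opens the side road, the traffic on it within the clock grows with [free catalyst], and if catalyst acts again at delivery, the rate of making target gains a second factor. She objected that both runs hold catalyst and reagent in the same proportion to substrate, so the readings do not tell the two apart. The reckoning was nevertheless committed on his assumption: an order near 2, one for each catalyst encounter inside the clock.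

The forecast is lower, at 1 within 0.7 to 1.1, in its words “Assuming the catalyst acts here, the order is about 1”.

The flask gives an order of 1.9, at 0.598 min.

    substrate + free catalyst ⇌ free catalyst + open intermediate (K = 2.50, k = 0.00380 M⁻¹ s⁻¹)
    free catalyst + open intermediate ⇌ catalyst intermediate (K = 0.260 M⁻¹, k = 0.0240 M⁻¹ s⁻¹)
    reagent + catalyst intermediate → free catalyst + target (k = 0.00360 M⁻¹ s⁻¹)
    2 substrate → homo dimer (k = 4.40 × 10⁻⁴ M⁻¹ s⁻¹)

That flask's pairing clock is reckoned on the turning of 2 substrate into homo dimer, which holds no catalyst. Take that step out of the same flask and the order falls to 0.97. Free catalyst must then remove the substrate itself, which by the forward step at the charged loading is reckoned to take about 6.00 min, or 11.7 times the pairing clock, and the rate at that conversion stands at 12.8 times the actual one.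

All runs are simulated with constants of no real substance, noise included.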